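**Plan**
- Retrosynthetic cuts: the C6–O ester; C11–C12 (B-alkyl Suzuki–Miyaura); C9=C11 (Peterson olefination of a C9 ketone); C1–C10 (ring A, 6-endo radical conjugate addition); C8–O (conjugate borylation); C4–C5 (radical alkylation of a quinone).
- Enabling feature: ring B is a disguised 2,6-dimethyl-1,4-benzoquinone (oxygen on C6 and C9, methyls on C8 and C10). With C6=O and C5=C10, the quaternary C10 is the β-carbon of an enone whose α-carbon C5 carries the C4–C3–C2–C1 chain.
- Forward order: ring B is bought as the quinone → chain on C5 → C9 masked as ketal → C8–OH → ring A closed by C1–C10 → C6 reduced → C9 methylenated → side chain joined at C11 → angelate.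
- Stereochemistry: C8 by copper-catalysed enantioselective borylation; C10 and C5 together in the ring closure, relayed from C8; C6 by thermodynamic ketone reduction; C9 by α-face hydroboration; 12Z from a Z-iodo diene; ester Z from angelic acid.

Key step: step 8

Remark: labdane numbering (C1–C20) is used for the atoms of every intermediate; α is the face of H-5, β the face of CH3-20. The antipode of the borylation ligand is the one that gives the 8R alcohol.

Step 1
Reactants: 1 isobutyric acid; 2 1-bromo-3-chloropropane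
Product: 3 5-chloro-2,2-dimethylpentanoic acid
Conditions: LiN(iPr)2 (2.1 equiv), THF, 0 °C; then 2, −20 → 23 °C; aq HCl
Reagents that add atoms: none
Why: SN2 alkylation of the carboxylic acid dianion at the C–Br end (bromide is the better leaving group) builds the gem-dimethyl carbon that becomes C4 and leaves the chloride as the latent C1 radical site.

Step 2
Reactants: 3 5-chloro-2,2-dimethylpentanoic acid; 4 2,6-dimethyl-1,4-benzoquinone
Product: 5 2-(5-chloro-2-methylpentan-2-yl)-3,5-dimethyl-1,4-benzoquinone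
Conditions: AgNO3 (0.2 equiv), (NH4)2S2O8, MeCN/H2O, 65 °C
Reagents that add atoms: none
Why: Minisci-type silver/persulfate oxidative decarboxylation gives the nucleophilic tertiary radical, which adds to one of the two equivalent unsubstituted quinone positions and is re-oxidized to the quinone, forming C4–C5.

Step 3
Reactants: 5 2-(5-chloro-2-methylpentan-2-yl)-3,5-dimethyl-1,4-benzoquinone
Product: 6 2-(5-chloro-2-methylpentan-2-yl)-3,5-dimethylbenzene-1,4-diol
Conditions: Na2S2O4, EtOAc/H2O, 23 °C
Reagents that add atoms: none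
Why: Two-electron dithionite reduction of a quinone to its hydroquinone, which makes the two oxygens (on C6 and C9) separately addressable.

Step 4
Reactants: 6 2-(5-chloro-2-methylpentan-2-yl)-3,5-dimethylbenzene-1,4-diol
Product: 7 2-(5-chloro-2-methylpentan-2-yl)-4-(2-hydroxyethoxy)-3,5-dimethylphenol
Conditions: BrCH2CH2OH (1.1 equiv), K2CO3, DMF, 50 °C, N2
Reagents that add atoms: 2-bromoethanol, OCCBr
Why: Williamson etherification should occur at the hydroxyl between the two methyls (O on C9), because the other hydroxyl is shielded by the ortho tert-alkyl group, itself buttressed by its neighbouring methyl.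

Step 5
Reactants: 7 2-(5-chloro-2-methylpentan-2-yl)-4-(2-hydroxyethoxy)-3,5-dimethylphenol
Product: 8 7-(5-chloro-2-methylpentan-2-yl)-6,10-dimethyl-1,4-dioxaspiro[4.5]deca-6,9-dien-8-one
Conditions: PhI(OAc)2, MeCN, 0 °C
Reagents that add atoms: none
Why: Oxidative dearomatization of a para-alkoxyphenol by the trivalent iodine reagent, with the pendant hydroxyl trapping C9 (spiroketalization), gives the achiral quinone monoketal with C6=O free and C9 masked.

Step 6
Reactants: 8 7-(5-chloro-2-methylpentan-2-yl)-6,10-dimethyl-1,4-dioxaspiro[4.5]deca-6,9-dien-8-one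
Product: 10 (10R)-7-(5-chloro-2-methylpentan-2-yl)-10-hydroxy-6,10-dimethyl-1,4-dioxaspiro[4.5]dec-6-en-8-one, via pinacol boronate 9 (not isolated)
Conditions: CuCl (5 mol %), (R,R)-QuinoxP* (6 mol %), NaOtBu (10 mol %), B2pin2, MeOH, THF, 0 °C; then H2O2, aq NaHCO3, 0 °C
Reagents that add atoms: bis(pinacolato)diboron (boron of 9), CC1(C)OB(OC1(C)C)B1OC(C)(C)C(C)(C)O1; hydrogen peroxide (oxygen of 10), OO
Why: Copper-catalysed enantioselective conjugate borylation of the less hindered β-methyl enone (C7=C8; the C5=C10 enone is tetrasubstituted and flanked by the tert-alkyl group) followed by stereoretentive C–B oxidation; the chiral bisphosphine–copper boryl complex selects the face of C8 and sets 8R (8α-OH, 8β-CH3).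

Step 7
Reactants: 10 (10R)-7-(5-chloro-2-methylpentan-2-yl)-10-hydroxy-6,10-dimethyl-1,4-dioxaspiro[4.5]dec-6-en-8-one
Product: 11 (10R)-10-hydroxy-7-(5-iodo-2-methylpentan-2-yl)-6,10-dimethyl-1,4-dioxaspiro[4.5]dec-6-en-8-one
Conditions: NaI, 2-butanone, 80 °C
Reagents that add atoms: sodium iodide, [Na+].[I-]
Why: Finkelstein halide exchange (SN2 at the primary C1, driven by precipitation of NaCl) installs the radical precursor under neutral conditions that leave the β-hydroxy enone untouched.

Step 8
Reactants: 11 (10R)-10-hydroxy-7-(5-iodo-2-methylpentan-2-yl)-6,10-dimethyl-1,4-dioxaspiro[4.5]dec-6-en-8-one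
Product: 12 (5S,8R,10S)-8α-hydroxy-11-nordrimane-6,9-dione 9-ethylene ketal (trans-decalin)
Conditions: Bu3SnH (1.3 equiv), AIBN (0.2 equiv), PhH (0.005 M), 80 °C, slow addition
Reagents that add atoms: none
Why: Tin-radical iodine abstraction gives the primary C1 radical, which adds to C10, the β-carbon of the C6 enone, and the resulting C5 α-keto radical takes a hydrogen atom from Bu3SnH in a radical chain. The closest known type is the 6-endo radical conjugate addition (Giese-type cyclization) of α-(ω-haloalkyl)cycloalkenones. Ring A closes in the 6-endo-trig mode, since 5-exo attack would hit C5, the polarity-mismatched α-carbon that also carries the quaternary C4. C10 is controlled by the C8 carbinol: in the sofa conformer with 8-CH3 equatorial and 8-OH axial the radical enters axially on the α-face beside the small axial OH, whereas β-attack would be 1,3-diaxial to the 8-methyl, so CH3-20 ends β and cis to CH3-17. C5 is set in the hydrogen transfer, which comes from the α-face because the β-face is screened by the axial methyls on C10 and C4, giving the trans ring fusion. The step needs ring closure to outrun direct reduction of the primary radical, which the gem-dimethyl group on C4, the polarity match, strain release of the twisted tetrasubstituted enone and slow addition of the hydride should secure.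

Step 9
Reactants: 12 (5S,8R,10S)-8α-hydroxy-11-nordrimane-6,9-dione 9-ethylene ketal
Product: 13 (5S,6S,8R,10S)-6α,8α-dihydroxy-11-nordriman-9-one ethylene ketal
Conditions: Li, NH3 (l)/THF, −78 °C; NH4Cl
Reagents that add atoms: none
Why: Dissolving-metal (Birch-type electron-transfer) reduction of the ketone proceeds through the ketyl and gives the thermodynamically favoured equatorial 6α-alcohol, the axial 6β-alcohol being 1,3-diaxial to the methyls on C10 and C4.

Step 10
Reactants: 13 (5S,6S,8R,10S)-6α,8α-dihydroxy-11-nordriman-9-one ethylene ketal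
Product: 14 (5S,6S,8R,10S)-6α,8α-dihydroxy-11-nordriman-9-one
Conditions: 2 M HCl, THF, 40 °C
Reagents that add atoms: water, O
Why: Acid-catalysed ketal hydrolysis, helped by strain release at the crowded C9, unmasks a ketone that has no α-hydrogen (C8 and C10 are quaternary).

Step 11
Reactants: 14 (5S,6S,8R,10S)-6α,8α-dihydroxy-11-nordriman-9-one
Product: 16 (5S,6S,8R,10S)-drim-9(11)-ene-6α,8α-diol, via β-hydroxysilane 15 (not isolated)
Conditions: Me3SiCH2Li (4 equiv), THF, −78 → 0 °C; aq NH4Cl; then KH, THF, 23 °C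
Reagents that add atoms: (trimethylsilyl)methyllithium, [Li]C[Si](C)(C)C
Why: Peterson olefination: the non-enolizable C9 ketone accepts the α-silyl carbanion and the potassium alkoxide loses trimethylsilanolate by syn-elimination to the exocyclic C9=C11 alkene, so the C9 configuration of adduct 15 is of no consequence.

Step 12
Reactants: 17 prop-2-yn-1-ol
Product: 19 (Z)-3-iodo-2-methylprop-2-en-1-ol, via alkenylmagnesium alkoxide 18 (not isolated)
Conditions: MeMgBr (2.2 equiv), CuI (10 mol %), THF, −10 → 23 °C; then I2, −78 → 0 °C; aq NH4Cl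
Reagents that add atoms: methylmagnesium bromide, C[Mg]Br; iodine, II
Why: Copper-catalysed anti-carbomagnesiation of the propargylic magnesium alkoxide puts CH3 on C2 and magnesium on C3 cis to the CH2O group (chelate), and iodinolysis with retention gives the Z-iodoalkene.

Step 13
Reactants: 19 (Z)-3-iodo-2-methylprop-2-en-1-ol
Product: 20 (Z)-3-iodo-2-methylprop-2-enal
Conditions: MnO2, CH2Cl2, 23 °C
Reagents that add atoms: none
Why: Neutral MnO2 oxidation of the allylic alcohol gives the enal without acid or base that could isomerize the Z-alkene; the aldehyde is used at once.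

Step 14
Reactants: 20 (Z)-3-iodo-2-methylprop-2-enal
Product: 21 (Z)-1-iodo-2-methylbuta-1,3-diene
Conditions: Ph3PCH3Br, NaN(SiMe3)2, THF, −78 → 0 °C
Reagents that add atoms: methyltriphenylphosphonium bromide, C[P+](c1ccccc1)(c1ccccc1)c1ccccc1.[Br-]
Why: Wittig methylenation with the non-stabilized ylide at low temperature converts CHO into the vinyl group and leaves the trisubstituted Z-iodoalkene geometry intact.

Step 15
Reactants: 16 (5S,6S,8R,10S)-drim-9(11)-ene-6α,8α-diol; 21 (Z)-1-iodo-2-methylbuta-1,3-diene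
Product: 23 (5S,6S,8R,9R,10S,12Z)-labda-12,14-diene-6α,8α-diol, via B-alkyl-9-BBN adduct 22 (not isolated)
Conditions: 9-BBN (3.5 equiv), THF, 23 → 60 °C; then 21, PdCl2(dppf) (5 mol %), aq K3PO4, DMF, 23 °C
Reagents that add atoms: 9-borabicyclo[3.3.1]nonane (boron of 22), [H]B1C2CCCC1CCC2
Why: Hydroboration puts boron on the terminal C11 and hydrogen on C9 from the α-face (the β-face is closed by the axial methyls on C8 and C10), which sets C9 with the side chain β-equatorial, and the B-alkyl Suzuki–Miyaura coupling joins C11 to C12 with retention of the Z geometry of 21.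

Step 16
Reactants: 23 (5S,6S,8R,9R,10S,12Z)-labda-12,14-diene-6α,8α-diol; 24 angelic acid ((Z)-2-methylbut-2-enoic acid)
Product: 25 (5S,6S,8R,9R,10S,12Z)-8α-hydroxylabda-12,14-dien-6α-yl (Z)-2-methylbut-2-enoate (target)
Conditions: 24, 2,4,6-Cl3C6H2COCl, Et3N, PhMe, 23 °C; then 23, 80 °C
Reagents that add atoms: none
Why: Yamaguchi-type mixed-anhydride acylation of the secondary equatorial 6-OH (the tertiary 8-OH does not react), run without a nucleophilic amine catalyst so that the Z (angelate) geometry is not isomerized to the tiglate.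

**Compound list**
1 | isobutyric acid | CC(C)C(=O)O | starting material
2 | 1-bromo-3-chloropropane | ClCCCBr | starting material
3 | 5-chloro-2,2-dimethylpentanoic acid | CC(C)(CCCCl)C(=O)O | intermediate
4 | 2,6-dimethyl-1,4-benzoquinone | CC1=CC(=O)C=C(C)C1=O | starting material
5 | 2-(5-chloro-2-methylpentan-2-yl)-3,5-dimethyl-1,4-benzoquinone | CC1=CC(=O)C(C(C)(C)CCCCl)=C(C)C1=O | intermediate
6 | 2-(5-chloro-2-methylpentan-2-yl)-3,5-dimethylbenzene-1,4-diol | Cc1cc(O)c(C(C)(C)CCCCl)c(C)c1O | intermediate
7 | 2-(5-chloro-2-methylpentan-2-yl)-4-(2-hydroxyethoxy)-3,5-dimethylphenol | Cc1cc(O)c(C(C)(C)CCCCl)c(C)c1OCCO | intermediate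
8 | 7-(5-chloro-2-methylpentan-2-yl)-6,10-dimethyl-1,4-dioxaspiro[4.5]deca-6,9-dien-8-one | CC1=CC(=O)C(C(C)(C)CCCCl)=C(C)C12OCCO2 | intermediate
9 | (10S)-7-(5-chloro-2-methylpentan-2-yl)-6,10-dimethyl-10-(4,4,5,5-tetramethyl-1,3,2-dioxaborolan-2-yl)-1,4-dioxaspiro[4.5]dec-6-en-8-one | C12(OCCO1)C(C)=C(C(C)(C)CCCCl)C(=O)C[C@@]2(C)B1OC(C)(C)C(C)(C)O1 | intermediate
10 | (10R)-7-(5-chloro-2-methylpentan-2-yl)-10-hydroxy-6,10-dimethyl-1,4-dioxaspiro[4.5]dec-6-en-8-one | C12(OCCO1)C(C)=C(C(C)(C)CCCCl)C(=O)C[C@@]2(C)O | intermediate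
11 | (10R)-10-hydroxy-7-(5-iodo-2-methylpentan-2-yl)-6,10-dimethyl-1,4-dioxaspiro[4.5]dec-6-en-8-one | C12(OCCO1)C(C)=C(C(C)(C)CCCI)C(=O)C[C@@]2(C)O | intermediate
12 | (5S,8R,10S)-8α-hydroxy-11-nordrimane-6,9-dione 9-ethylene ketal | C12(OCCO1)[C@@]3(C)CCCC(C)(C)[C@@H]3C(=O)C[C@@]2(C)O | intermediate
13 | (5S,6S,8R,10S)-6α,8α-dihydroxy-11-nordriman-9-one ethylene ketal | C12(OCCO1)[C@@]3(C)CCCC(C)(C)[C@@H]3[C@@H](O)C[C@@]2(C)O | intermediate
14 | (5S,6S,8R,10S)-6α,8α-dihydroxy-11-nordriman-9-one | O=C1[C@@]2(C)CCCC(C)(C)[C@@H]2[C@@H](O)C[C@@]1(C)O | intermediate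
15 | (5S,6S,8R,9R,10S)-9-[(trimethylsilyl)methyl]-11-nordrimane-6α,8α,9-triol (silylmethyl α, expected epimer) | C[Si](C)(C)C[C@@]1(O)[C@@]2(C)CCCC(C)(C)[C@@H]2[C@@H](O)C[C@@]1(C)O | intermediate
16 | (5S,6S,8R,10S)-drim-9(11)-ene-6α,8α-diol | C=C1[C@@]2(C)CCCC(C)(C)[C@@H]2[C@@H](O)C[C@@]1(C)O | intermediate
17 | prop-2-yn-1-ol | C#CCO | starting material
18 | (Z)-[3-(bromomagnesiooxy)-2-methylprop-1-en-1-yl]magnesium bromide | Br[Mg]OC/C(C)=C\[Mg]Br | intermediate
19 | (Z)-3-iodo-2-methylprop-2-en-1-ol | OC/C(C)=C\I | intermediate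
20 | (Z)-3-iodo-2-methylprop-2-enal | O=C/C(C)=C\I | intermediate
21 | (Z)-1-iodo-2-methylbuta-1,3-diene | C=C/C(C)=C\I | intermediate
22 | (5S,6S,8R,9R,10S)-11-(9-borabicyclo[3.3.1]nonan-9-yl)drimane-6α,8α-diol (drawn with free hydroxyls) | B1(C[C@@H]2[C@@]3(C)CCCC(C)(C)[C@@H]3[C@@H](O)C[C@@]2(C)O)C2CCCC1CCC2 | intermediate
23 | (5S,6S,8R,9R,10S,12Z)-labda-12,14-diene-6α,8α-diol | C=C/C(C)=C\C[C@@H]1[C@@]2(C)CCCC(C)(C)[C@@H]2[C@@H](O)C[C@@]1(C)O | intermediate
24 | angelic acid, (Z)-2-methylbut-2-enoic acid | C/C=C(/C)C(=O)O | starting material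
25 | (5S,6S,8R,9R,10S,12Z)-8α-hydroxylabda-12,14-dien-6α-yl (Z)-2-methylbut-2-enoate | C=C/C(C)=C\C[C@@H]1[C@@]2(C)CCCC(C)(C)[C@@H]2[C@@H](OC(=O)/C(C)=C\C)C[C@@]1(C)O | target

Total step count: 16. Longest linear sequence: 13 steps (steps 1–11, 15, 16).

**Steps most likely to fail**

Step 8. Closure at the crowded C10 may be too slow, so that hydrogen transfer to the primary C1 radical (simple deiodination) wins. The fallback sets out from 11: a nickel-catalysed reductive conjugate addition of the alkyl iodide to the enone (NiCl2(dme), neocuproine, Mn powder, Et3SiCl, DMF, 40 °C) has no hydrogen-atom donor in the flask and should give the triethylsilyl enol ether F1. Mild protonolysis (HCl, THF/H2O, 0 °C) should protonate C5 from the α-face and come back to the route at 12.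

Step 6. Conjugate borylation at C8, a β-carbon next to the spiro ketal, may stall or give low enantioselectivity. The fallback sets out from 8: asymmetric Weitz–Scheffer epoxidation of the C7=C8 enone under chiral phase-transfer catalysis (t-BuOOH, KOH, N-(9-anthracenylmethyl)cinchonidinium bromide, PhMe, 0 °C) should give the 7α,8α-epoxy ketone F2. Reductive opening of the C7–O bond with SmI2 (THF/MeOH, −78 °C) comes back to the route at 10.

Step 11. Addition of the silyl carbanion to the C9 carbonyl, which lies between two quaternary carbons, may fail, or the adduct may not eliminate. The fallback sets out from 14 and returns at 23, bypassing 16 and 21. The slim nucleophile HC≡CMgBr (THF, 0 °C) should give the propargylic triol F3. Meyer–Schuster rearrangement (VO(OSiPh3)3, xylene, 140 °C) should give the enal F4. Hydrogenation from the α-face (H2, Pd/C, EtOAc) should give the lactol F5, in which the 8-OH is closed on C12. Wittig reaction with Ph3P=C(I)CH3 (from Ph3PEtI, n-BuLi, I2, then NaN(SiMe3)2, THF, −78 °C) should give the Z-iodoalkene F6. Stille coupling with Bu3SnCH=CH2 (Pd(PPh3)4, CuI, DMF, 23 °C) then gives 23.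

**Further compounds**
F1 | step 8 | (8R,10S)-8α-hydroxy-6-(triethylsilyloxy)-11-nordrim-5-en-9-one ethylene ketal | C12(OCCO1)[C@@]3(C)CCCC(C)(C)C3=C(O[Si](CC)(CC)CC)C[C@@]2(C)O
F2 | step 6 | 7α,8α-epoxide of 8 (labdane C7 S, C8 R), 7-(5-chloro-2-methylpentan-2-yl)-9,10-epoxy-6,10-dimethyl-1,4-dioxaspiro[4.5]dec-6-en-8-one | C12(OCCO1)C(C)=C(C(C)(C)CCCCl)C(=O)[C@H]3O[C@@]23C
F3 | step 11 | (5S,6S,8R,9R,10S)-9-ethynyl-11-nordrimane-6α,8α,9-triol (ethynyl α, expected epimer) | C#C[C@@]1(O)[C@@]2(C)CCCC(C)(C)[C@@H]2[C@@H](O)C[C@@]1(C)O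
F4 | step 11 | (5S,6S,8R,10S)-6α,8α-dihydroxy-13,14,15,16-tetranorlabd-9(11)-en-12-al (drawn as the 9(11)Z isomer; either isomer serves) | O=C/C=C1/[C@@]2(C)CCCC(C)(C)[C@@H]2[C@@H](O)C[C@@]1(C)O
F5 | step 11 | (5S,6S,8R,9R,10S)-8α,12-epoxy-13,14,15,16-tetranorlabdane-6α,12-diol (lactol, both C12 anomers) | OC1C[C@@H]2[C@@]3(C)CCCC(C)(C)[C@@H]3[C@@H](O)C[C@@]2(C)O1
F6 | step 11 | (5S,6S,8R,9R,10S,12Z)-13-iodo-14,15-dinorlabd-12-ene-6α,8α-diol | I/C(C)=C\C[C@@H]1[C@@]2(C)CCCC(C)(C)[C@@H]2[C@@H](O)C[C@@]1(C)O
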